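# Proposed synthesis of CNP0519565.1: phorone + 3‑methylfurfural, Achmatowicz bridging and a transannular ketal Claisen rearrangement

## Analysis of the target

Biogenetic (elemane) numbering is used throughout. The ring is C5–C10; C14 is the methyl on C10; C1–C2 is the oxirane on C10; C4(=C3H2)–C15HO is the acrolein unit on C5; C11(=C13H2)–C12(=O)–O8 is the lactone fused at C7/C8; O6 is the free hydroxyl and O9 carries the isobutyrate.

The only carbocycle is the cyclohexane C5–C10, and every ring carbon is a stereocentre; the seventh stereocentre is the oxirane carbon C1. O8, O9 and the C1 branch lie on one face (α). C14, the C4 and C11 branches and O6 lie on the other face (β). This corresponds to a chair with the C5, C7 and C8 substituents equatorial and O6, O9 and C14 axial. The sensitive groups are two Michael acceptors (enal, α‑methylene lactone, both base‑labile), a terminal epoxide (acid‑labile), a cis‑vicinal ester/lactone pair (acyl migration) and a γ‑hydroxy enal (lactol formation, over‑oxidation). The hard parts are the all‑carbon quaternary C10 between the oxygenated C9 and the branched C5, the exocyclic stereocentre C1, and the two 2‑propenyl units at different oxidation levels.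

Three features invite the strategy:

- C5 and C7 both carry a CH2=C–C unit and flank the carbinol C6. The nine carbons C3, C4, C15, C5, C6, C7, C11, C12, C13 are the skeleton of phorone with its two isopropylidene arms deconjugated.
- The remaining six carbons C8, C9, C10, C14, C1, C2, with oxygen on C8, C9 and C2, are 3‑methylfuran‑2‑carbaldehyde.
- C10 (bearing the two‑carbon C1–C2 unit) next to C5 (bearing the 2‑propenyl unit) is the retron of a [3,3] shift, the oxygen analogue of the germacrene‑to‑elemene Cope rearrangement.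

## Retrosynthetic reasoning

**Oxidation levels of C12 and C15 (22 ⇐ 21 ⇐ 20 ⇐ 19).** The lactone carbonyl C12 and the aldehyde C15 are traced back to the methyl groups of two identical isopropenyl groups in 19. With O6 silylated, only the C7 arm has a free hydroxyl neighbour (O8), so one MnO2 oxidation of the twin allylic alcohols 20 gives lactone on one side and enal on the other (21). Desilylation is left for last, so the γ‑hydroxy enal is never exposed to an oxidant.

**Oxirane and O6 protection (19 ⇐ 17 ⇐ 15).** The C1–O–C2 oxirane is closed from the 1,2‑diol of 15 through its primary tosylate. The two secondary hydroxyls of 17 are told apart by accessibility (O8 equatorial, O6 axial and flanked).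

**C5, C6, C7 from a C6 ketone (15 ⇐ 14 ⇐ 13).** C5 and C7 are both α to a C6 carbonyl, so they need not be set earlier: equilibration of 13 funnels all epimers into the diequatorial ketone 14. Equatorial hydride attack then gives the axial 6β‑alcohol 15. The controlling elements are C8, C9 and C10, which are fixed before.

**C1, C2 and O8 from a cyclic enol ether (13 ⇐ 11).** The C1 hydroxyl and the C2 carbon of the diol come from oxidation of a cyclic enol ether O8–C2=C1–C10 in the bicycle 11. The same operation releases O8 and opens the bicycle to the monocyclic ketone.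

**Key cut, C5–C10 (11 ⇐ 9 via 10).** The bond between the quaternary C10 and C5 is cut by a retro‑Claisen: 11 is the [3,3] product of the allyl vinyl acetal 10 (C5=C6–O–C2–C1=C10), which is the enol ether of the bridged mixed ketal 9. The cut is made here because it removes the quaternary centre, the cyclohexane ring and the C5 2‑propenyl unit in one operation. The forward reaction has to form C5–C10 across the 2,9‑dioxabicyclo[3.3.1]nonene on the face fixed by the tether.

**C9 configuration (9 ⇐ 8 ⇐ 7).** The C9 ester must be trans to the C8–C7 bond on the pyran ring. It is reached by two operations from the open exo face of ketone 7: hydride (giving 8) and then carboxylate with inversion (giving 9).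

**Pyranone from furan (7 ⇐ 5 via 6).** The pyranone ring O8–C8–C9–C10–C1–C2 of 7 is the Achmatowicz product of the furylcarbinol 5. The lactol oxygen on C2 is tied to the C6 ketone as a mixed methyl ketal, which protects C6 and already contains the C2–O–C6 linkage needed for the Claisen.

**All fifteen carbons in one step (5 ⇐ 4 ⇐ 1 + 2).** The C7–C8 bond is an aldol bond between the γ‑dienolate 3 of phorone 1 (reacting at its α‑carbon) and 3‑methylfuran‑2‑carbaldehyde 2. The carbinol 4 is resolved to 5; C8 is the only stereocentre that has to be introduced with absolute control.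

## Alternatives that were turned down

**Alternative 1:** the textbook elemane disconnection, C10–C1 by conjugate addition. Vinyl cuprate would add to the 3‑methylcyclohexenone A1 (all‑cis 4,6‑diisopropenyl‑5‑silyloxy) to give the quaternary ketone A2; enolate oxidation at C9, reduction at C8 and epoxidation of the vinyl group would follow. It was turned down for three reasons. A1 already contains the contiguous C5/C6/C7 triad in its least stable all‑cis arrangement, and no short access to it is apparent. The monoterpene enones normally used for this step give the 1,3‑trans relationship of the C5 and C7 branches, because cuprates add anti to the existing branch. The monosubstituted vinyl group of A2 would have to be epoxidised with no element that controls C1.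

**Alternative 2:** the biomimetic disconnection, C5–C10 by Cope rearrangement of a germacranolide. The (1(10)E,4Z)‑germacradien‑8,12‑olide A3 would rearrange through a chair to the 1,2‑divinyl compound A4. It was turned down because A3 is a ten‑membered carbocycle with two trans‑trisubstituted alkenes, four contiguous stereocentres and a 4‑formyl group, so it is harder to make than the target. The Cope equilibrium is not under control, and A4 again leaves C1 to an uncontrolled epoxidation.

**Alternative 3:** dearomatisation. Birch reduction–methylation of a 3,5‑dimethoxybenzoic acid would give the diene acid A5, which maps all six ring carbons with oxygen at C6 and C8 and the quaternary C10 carrying C14 and C1. It was turned down because A5 is achiral and no stereocentre is set by the key step. The two enantiotopic arms must then be told apart (oxygen at C9, carbon at C5) relative to a methyl and a carboxyl group of similar size. The two 2‑propenyl units would require α‑alkenylation of ketones, for which there is no short reliable method.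

Key step: step 6

## Route

Assumption (chemistry): the target is handled as the open γ‑hydroxy enal that is drawn; a ring–chain equilibrium with the O6–C15 lactol, if present, is the same compound in solution.

Step 1
Reactants: 1 phorone (2,6‑dimethylhepta‑2,5‑dien‑4‑one); 2 3‑methylfuran‑2‑carbaldehyde
Product: 4 rac‑3‑[hydroxy(3‑methylfuran‑2‑yl)methyl]‑2,6‑dimethylhepta‑1,5‑dien‑4‑one (both C7 epimers), via lithium dienolate 3 (not isolated)
Conditions: LDA (1.05 equiv), THF, −78 °C; then 2, −78 °C; AcOH quench at −78 °C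
Reagents that add atoms: none
Why: Phorone has only γ‑hydrogens, so LDA should give the cross‑conjugated dienolate 3, which adds to the non‑enolisable aldehyde at its α‑carbon through a closed transition state (deconjugative aldol reaction). C8 is formed racemic and is resolved in step 2; C7 is epimerisable and converges in step 8.

Step 2
Reactants: 4 racemic aldol
Product: 5 (8R)‑3‑[(R)‑hydroxy(3‑methylfuran‑2‑yl)methyl]‑2,6‑dimethylhepta‑1,5‑dien‑4‑one (C7 epimers), recovered
Conditions: Ti(Oi‑Pr)4 (0.2 equiv), L‑(+)‑DIPT (0.24 equiv), t‑BuOOH (0.6 equiv), 4 Å MS, CH2Cl2, −20 °C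
Reagents that add atoms: none
Why: Sharpless kinetic resolution of a 2‑furylcarbinol: with L‑(+)‑tartrate the (S)‑carbinol should be oxidised much faster (to its pyranone) and the (R)‑carbinol recovered past half conversion. The furan acts as the allylic alkene, and the homoallylic isopropenyl group should react far more slowly; at most half of 4 is carried on.

Step 3
Reactants: 5 (8R)‑furylcarbinol
Product: 7 bridged methyl ketal, 3‑methoxy‑7‑methyl‑3‑(2‑methylprop‑1‑en‑1‑yl)‑4‑(prop‑1‑en‑2‑yl)‑2,9‑dioxabicyclo[3.3.1]non‑7‑en‑6‑one, via pyranone lactol 6 (not isolated)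
Conditions: NBS, NaHCO3, THF–H2O (4:1), 0 °C; then CSA (cat.), MeOH, 3 Å MS, 0 °C → rt
Reagents that add atoms: water (O); methanol (CO)
Why: Achmatowicz rearrangement turns the furylcarbinol into lactol 6 without touching C8; the lactol hydroxyl adds to the 1,5‑related C6 ketone and the hemiketal is capped by methanol. The bridge can form only with C2–O cis to C8–C7, which fixes the acetal centre; the furan should react with NBS far faster than the alkenes.

Step 4
Reactants: 7 bridged ketal ketone
Product: 8 the C9 alcohol with the hydroxyl endo (cis to C8–C7 on the pyran ring)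
Conditions: NaBH4, CeCl3·7H2O, MeOH, −78 °C
Reagents that add atoms: none
Why: Luche 1,2‑reduction of the only remaining carbonyl (C6 is masked as the ketal). Hydride should enter from the open exo face of the pyranone, because the ketal bridge covers the other face.

Step 5
Reactants: 8 endo allylic alcohol
Product: 9 the C9 isobutyrate with the ester exo (trans to C8–C7)
Conditions: i‑PrCO2H, PPh3, DIAD, toluene, 0 °C → rt
Reagents that add atoms: isobutyric acid (CC(C)C(=O)O)
Why: Mitsunobu esterification with inversion at the allylic carbinol; the carboxylate enters from the same open exo face, which gives the C9 configuration of the target. The ester is installed before C9 becomes neopentylic.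

Step 6
Reactants: 9 bridged mixed ketal
Product: 11 5‑methyl‑7‑oxo‑6,8‑di(prop‑1‑en‑2‑yl)‑2‑oxabicyclo[3.3.1]non‑3‑en‑9‑yl 2‑methylpropanoate (C8, C9, C10 as in the target; C5 and C7 epimer mixtures), via dienyl acetal 10 (not isolated)
Conditions: EtCO2H (5 mol%), o‑xylene, 140 °C, MeOH removed (4 Å MS)
Reagents that add atoms: none
Why: Acid‑catalysed loss of methanol from the mixed ketal gives the C6 oxocarbenium ion, which loses a γ‑proton to the dienyl acetal 10; the isomeric C6=C7 enol ether is in equilibrium with it but cannot rearrange, since that would need a four‑membered ring. 10 is an allyl vinyl acetal (C5=C6–O–C2–C1=C10) whose two ends face each other across the dioxabicyclo[3.3.1]nonene, and a concerted, boat‑like [3,3] shift breaks C2–O and forms C5–C10. The closest known reactions are the ketal Claisen rearrangement of allylic alcohols with ketone ketals (Saucy–Marbet type), Claisen rearrangements of allyl vinyl acetals, which the oxygen on the allylic carbon accelerates, and Claisen ring contractions of 2‑alkenyl dihydropyrans. The step closes the cyclohexanone ring C5–C10 transannularly, by contraction of the eight‑membered periphery of the bicycle, and leaves O8–C2=C1–C10 as a cyclic enol ether. C10 is set by the tether: C5 can reach only the pyran face that carries the C8–C7 bond, so the C1 branch ends cis to O8 and to the exo C9 ester, all three α. C5 arises from whichever enol ether geometry reacts and is not controlled; it is corrected in step 8, as is C7. The selectivity needed is [3,3] bond formation at C10 in preference to ionisation of the acetal with C–C bond formation at C2. A weak acid in a non‑polar solvent and the exo position of the C9 ester, which leaves the reacting face free, should secure it.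

Step 7
Reactants: 11 bicyclic enol ether
Product: 13 monocyclic triol ketone (C1, C2, C8 hydroxyls; C6 ketone; C9 isobutyrate; C5/C7 epimer mixtures), via hydroxy lactol 12 (not isolated)
Conditions: DMDO (1.05 equiv), acetone–CH2Cl2, −78 °C; H2O–THF, 0 °C; then NaBH4, EtOH, −30 °C
Reagents that add atoms: dimethyldioxirane (CC1(C)OO1); water (O)
Why: Epoxidation of the glycal‑type enol ether, which should be much faster than that of the 1,1‑disubstituted alkenes, is expected from the outer face because the carbocyclic bridge (C6) covers the inner face; this sets C1. Hydrolysis at C2 and borohydride reduction of the α‑hydroxy lactol through its aldehyde form free O8 and open the bicycle; the hindered 2,6‑disubstituted C6 ketone should survive at low temperature.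

Step 8
Reactants: 13 triol ketone (epimer mixtures at C5 and C7)
Product: 14 5β,7β‑triol ketone (both isopropenyl groups equatorial)
Conditions: CSA (10 mol%), CHCl3, 40 °C
Reagents that add atoms: none
Why: Acid‑catalysed enolisation equilibrates both α‑centres. C8–C10 fix the chair with O8 equatorial, and an axial isopropenyl group at C5 or C7 would be syn‑axial to the axial C9 ester, so all epimers should funnel into the diequatorial isomer. Kinetic α‑protonation of the dienols keeps the alkenes out of conjugation.

Step 9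
Reactants: 14 equilibrated ketone
Product: 15 tetraol with the axial 6β‑hydroxyl
Conditions: L‑Selectride (excess), THF, −78 → −20 °C; aq. NH4Cl
Reagents that add atoms: none
Why: Axial attack at C6 is blocked by the axial C14 methyl, so the bulky hydride should enter equatorially and give the axial alcohol. The hindered isobutyrate is expected to survive at low temperature.

Step 10
Reactants: 15 tetraol
Product: 17 epoxy diol (C1–C2 oxirane; O6 and O8 free), via primary tosylate 16 (not isolated)
Conditions: TsCl, Et3N, Bu2SnO (2 mol%), CH2Cl2, 0 °C; then DBU, rt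
Reagents that add atoms: none
Why: Tin‑catalysed tosylation selects the primary hydroxyl of the 1,2‑diol, and the C1 oxygen closes the oxirane by 3‑exo‑tet displacement with retention at C1. DBU in an aprotic solvent should avoid alkoxide‑driven acyl migration from O9 to O8.

Step 11
Reactants: 17 epoxy diol
Product: 19 O6‑triethylsilyl ether with O8 free, via bis‑silyl ether 18 (not isolated)
Conditions: TMSCl, imidazole, CH2Cl2, −40 °C; TESOTf, 2,6‑lutidine, −78 °C; then citric acid, MeOH, 0 °C
Reagents that add atoms: triethylsilyl trifluoromethanesulfonate (CC[Si](CC)(CC)OS(=O)(=O)C(F)(F)F)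
Why: Silylation follows accessibility: TMSCl takes the equatorial O8, TESOTf then silylates the hindered axial O6, and mild acid should remove only the trimethylsilyl ether.

Step 12
Reactants: 19 bis‑isopropenyl compound
Product: 20 twin allylic alcohol (C12–OH and C15–OH)
Conditions: SeO2 (0.5 equiv), t‑BuOOH, CH2Cl2, 0 °C → rt
Reagents that add atoms: selenium dioxide (O=[Se]=O); tert‑butyl hydroperoxide (CC(C)(C)OO)
Why: Sharpless–Umbreit allylic oxidation (ene reaction, then [2,3] shift) of both isopropenyl groups at their methyl groups, which react in preference to the ring methines. Any aldehyde formed by over‑oxidation converges in step 13.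

Step 13
Reactants: 20 twin allylic alcohol
Product: 21 O6‑triethylsilyl ether of the target (8,12‑lactone and C15 enal in place)
Conditions: activated MnO2 (excess), CH2Cl2, rt
Reagents that add atoms: none
Why: MnO2 oxidises both allylic alcohols to 2‑substituted acroleins. The C12 aldehyde is trapped by the free O8 as a lactol and oxidised on to the trans‑fused α‑methylene lactone, whereas the C15 aldehyde has no free hydroxyl partner and should stay an enal.

Step 14
Reactants: 21 silyl ether
Product: 22 target, CNP0519565.1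
Conditions: HF·pyridine, pyridine, THF, 0 °C
Reagents that add atoms: none
Why: Buffered fluoride cleavage of the triethylsilyl ether; the epoxide, enal, α‑methylene lactone and isobutyrate are expected to tolerate these conditions.

## Compound list

1 | phorone (2,6‑dimethylhepta‑2,5‑dien‑4‑one) | CC(C)=CC(=O)C=C(C)C | starting material
2 | 3‑methylfuran‑2‑carbaldehyde | Cc1ccoc1C=O | starting material
3 | lithium 2,6‑dimethylhepta‑1,3,5‑trien‑4‑olate | C=C(C)C=C([O-])C=C(C)C.[Li+] | intermediate (not isolated)
4 | rac‑3‑[hydroxy(3‑methylfuran‑2‑yl)methyl]‑2,6‑dimethylhepta‑1,5‑dien‑4‑one (racemate, both C7 epimers) | CC(C)=CC(=O)C(C(C)=C)C(O)c1occc1C | intermediate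
5 | 3‑[(R)‑hydroxy(3‑methylfuran‑2‑yl)methyl]‑2,6‑dimethylhepta‑1,5‑dien‑4‑one (C8 R; C7 epimers) | CC(C)=CC(=O)C(C(C)=C)[C@@H](O)c1occc1C | intermediate
6 | (2R)‑6‑hydroxy‑4‑methyl‑2‑[4‑methyl‑2‑oxo‑1‑(prop‑1‑en‑2‑yl)pent‑3‑en‑1‑yl]‑2H‑pyran‑3(6H)‑one (anomers) | CC(C)=CC(=O)C(C(C)=C)[C@H]1OC(O)C=C(C)C1=O | intermediate (not isolated)
7 | 3‑methoxy‑7‑methyl‑3‑(2‑methylprop‑1‑en‑1‑yl)‑4‑(prop‑1‑en‑2‑yl)‑2,9‑dioxabicyclo[3.3.1]non‑7‑en‑6‑one (C8 as in 5; acetal C2–O cis to C8–C7; ketal carbon and C7 as epimer mixtures) | COC1(C=C(C)C)O[C@H]2C=C(C)C(=O)[C@H](O2)C1C(C)=C | intermediate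
8 | the 6‑ol of 7 (biogenetic C9), hydroxyl endo, cis to the C8–C7 bond | COC1(C=C(C)C)O[C@H]2C=C(C)[C@@H](O)[C@H](O2)C1C(C)=C | intermediate
9 | the 6‑yl 2‑methylpropanoate of 7 (biogenetic C9), ester exo, trans to the C8–C7 bond | COC1(C=C(C)C)O[C@H]2C=C(C)[C@H](OC(=O)C(C)C)[C@H](O2)C1C(C)=C | intermediate
10 | 7‑methyl‑3‑(2‑methylprop‑2‑en‑1‑ylidene)‑4‑(prop‑1‑en‑2‑yl)‑2,9‑dioxabicyclo[3.3.1]non‑7‑en‑6‑yl 2‑methylpropanoate (dienyl acetal) | C=C(C)C=C1O[C@H]2C=C(C)[C@H](OC(=O)C(C)C)[C@H](O2)C1C(C)=C | intermediate (not isolated)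
11 | 5‑methyl‑7‑oxo‑6,8‑di(prop‑1‑en‑2‑yl)‑2‑oxabicyclo[3.3.1]non‑3‑en‑9‑yl 2‑methylpropanoate (O8, O9 and the C1 branch all cis; C5, C7 epimer mixtures) | O1[C@@H]2C(C(C)=C)C(=O)C(C(C)=C)[C@](C)(C=C1)[C@@H]2OC(=O)C(C)C | intermediate
12 | 3,4‑dihydroxy‑5‑methyl‑7‑oxo‑6,8‑di(prop‑1‑en‑2‑yl)‑2‑oxabicyclo[3.3.1]nonan‑9‑yl 2‑methylpropanoate (hydroxy lactol, C1–OH on the outer face) | O1[C@@H]2C(C(C)=C)C(=O)C(C(C)=C)[C@](C)([C@@H](O)C1O)[C@@H]2OC(=O)C(C)C | intermediate (not isolated)
13 | 2‑(1,2‑dihydroxyethyl)‑6‑hydroxy‑2‑methyl‑4‑oxo‑3,5‑di(prop‑1‑en‑2‑yl)cyclohexyl 2‑methylpropanoate (C1, C8, C9, C10 as in the target; C5, C7 epimer mixtures) | O[C@@H]2C(C(C)=C)C(=O)C(C(C)=C)[C@](C)([C@@H](O)CO)[C@@H]2OC(=O)C(C)C | intermediate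
14 | the 5β,7β isomer of 13 (both isopropenyl groups equatorial) | O[C@@H]2[C@@H](C(C)=C)C(=O)[C@@H](C(C)=C)[C@](C)([C@@H](O)CO)[C@@H]2OC(=O)C(C)C | intermediate
15 | 2‑(1,2‑dihydroxyethyl)‑4,6‑dihydroxy‑2‑methyl‑3,5‑di(prop‑1‑en‑2‑yl)cyclohexyl 2‑methylpropanoate (6β‑OH axial) | O[C@@H]2[C@@H](C(C)=C)[C@@H](O)[C@@H](C(C)=C)[C@](C)([C@@H](O)CO)[C@@H]2OC(=O)C(C)C | intermediate
16 | primary (C2) p‑toluenesulfonate of 15 | O[C@@H]2[C@@H](C(C)=C)[C@@H](O)[C@@H](C(C)=C)[C@](C)([C@@H](O)COS(=O)(=O)c1ccc(C)cc1)[C@@H]2OC(=O)C(C)C | intermediate (not isolated)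
17 | 4,6‑dihydroxy‑2‑methyl‑2‑(oxiran‑2‑yl)‑3,5‑di(prop‑1‑en‑2‑yl)cyclohexyl 2‑methylpropanoate | O[C@@H]2[C@@H](C(C)=C)[C@@H](O)[C@@H](C(C)=C)[C@](C)([C@@H]1CO1)[C@@H]2OC(=O)C(C)C | intermediate
18 | O6‑triethylsilyl O8‑trimethylsilyl ether of 17 | C[Si](C)(C)O[C@@H]2[C@@H](C(C)=C)[C@@H](O[Si](CC)(CC)CC)[C@@H](C(C)=C)[C@](C)([C@@H]1CO1)[C@@H]2OC(=O)C(C)C | intermediate (not isolated)
19 | O6‑triethylsilyl ether of 17 (O8 free) | O[C@@H]2[C@@H](C(C)=C)[C@@H](O[Si](CC)(CC)CC)[C@@H](C(C)=C)[C@](C)([C@@H]1CO1)[C@@H]2OC(=O)C(C)C | intermediate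
20 | 6‑hydroxy‑3,5‑bis(3‑hydroxyprop‑1‑en‑2‑yl)‑2‑methyl‑2‑(oxiran‑2‑yl)‑4‑(triethylsilyloxy)cyclohexyl 2‑methylpropanoate | O[C@@H]2[C@@H](C(=C)CO)[C@@H](O[Si](CC)(CC)CC)[C@@H](C(=C)CO)[C@](C)([C@@H]1CO1)[C@@H]2OC(=O)C(C)C | intermediate
21 | O6‑triethylsilyl ether of the target | C=C1C(=O)O[C@@H]2[C@@H]1[C@@H](O[Si](CC)(CC)CC)[C@@H](C(=C)C=O)[C@](C)([C@@H]1CO1)[C@@H]2OC(=O)C(C)C | intermediate
22 | CNP0519565.1 (1,2‑epoxy‑6β‑hydroxy‑9α‑isobutyryloxy‑15‑oxoelema‑3,11(13)‑dien‑8α,12‑olide) | C=C1C(=O)O[C@@H]2[C@@H]1[C@@H](O)[C@@H](C(=C)C=O)[C@](C)([C@@H]1CO1)[C@@H]2OC(=O)C(C)C | target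

## Step count and risk

Total step count: 14. Longest linear sequence: 14 steps (fully linear from 1 and 2).

**Step 6 (key step).** Two things may go wrong. The allylic acetal may ionise at C2 under the acidic, hot conditions and the tethered dienol ether may then bond to C2 instead of C10; or the bridged acetal may not reach the boat‑like geometry, so that only enol ether isomerisation and slow decomposition occur. The fallback replaces the pericyclic step by a palladium‑mediated closure; it sets out from 9 and returns at 11.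
- Aqueous acetic acid in THF hydrolyses the ketal to the lactol–enone F1.
- Et3SiH/BF3·OEt2 at −40 °C removes the anomeric hydroxyl to give the 3,6‑dihydro‑2H‑pyran F2.
- I2/DMAP iodinates the enone at C5 to the iodo‑enone F3.
- An intramolecular Heck reaction (Pd(OAc)2, PPh3, Ag2CO3, MeCN, 80 °C) closes C5–C10 in the 6‑exo mode on the tether face. β‑Hydride elimination toward C2 gives the cyclic enol ether with an isopropylidene group at C5, F4.
- Deconjugative protonation of its dienolate (LDA, −78 °C; AcOH) gives 11.

**Step 3.** The hemiketal between the lactol and the conjugated C6 ketone may not be favoured, so methanol may cap the anomeric position instead and leave a monocyclic methyl glycoside with a free enone; step 4 would then lose chemoselectivity and the Claisen linkage would be missing. The fallback sets out from 6 and returns at 10. MsCl/Et3N converts the lactol directly, through sulfonate departure with participation of the ketone oxygen and γ‑deprotonation, into the C9‑keto dienyl acetal F5. Luche reduction gives the endo alcohol F6, and the Mitsunobu reaction of step 5 then gives 10, which is heated as in step 6.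

**Step 1.** The aldolate may revert on warming and re‑add through the γ‑carbon, or proton transfer may compete, so that regiochemical control is lost. The fallback sets out from 1 and returns at 5. The dienolate 3 (2 equiv) is acylated with methyl 3‑methylfuran‑2‑carboxylate to the 1,3‑diketone F7. Noyori transfer hydrogenation (RuCl[(R,R)‑TsDPEN](p‑cymene), HCO2H/Et3N) should reduce the furyl ketone enantioselectively to 5. This also removes the resolution of step 2.

**Step 7.** Borohydride may reduce the C6 ketone before C5 and C7 have been equilibrated, or the bridged lactol may open too slowly. The fallback sets out from 12 and returns at 15, bypassing steps 8 and 9.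
- Fétizon oxidation (Ag2CO3 on Celite) gives the α‑hydroxy lactone F8.
- TsOH in methanol opens the strained bridged lactone and equilibrates C5/C7 in the same operation, giving the hydroxy ester ketone F9.
- L‑Selectride gives the 6β‑alcohol F10.
- NaBH4 in ethanol reduces only the α‑hydroxy ester, giving 15.

**Step 8.** Under acid the isobutyryl group may migrate from O9 to the free cis O8, a hydroxyl may add to a protonated isopropenyl group, or the alkenes may move into conjugation. The fallback sets out from 13 and returns at 14. All three hydroxyls are silylated with N‑(trimethylsilyl)imidazole to the tris‑silyl ether F11. DBU in toluene at 60 °C equilibrates C5 and C7 with no free hydroxyl present, giving the tris‑silyl ether F12. Citric acid in methanol then gives 14.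

## Further compounds

F1 | step 6 | 6‑hydroxy‑4‑methyl‑2‑[4‑methyl‑2‑oxo‑1‑(prop‑1‑en‑2‑yl)pent‑3‑en‑1‑yl]‑3,6‑dihydro‑2H‑pyran‑3‑yl 2‑methylpropanoate | CC(C)=CC(=O)C(C(C)=C)[C@H]1OC(O)C=C(C)[C@@H]1OC(=O)C(C)C
F2 | step 6 | 4‑methyl‑2‑[4‑methyl‑2‑oxo‑1‑(prop‑1‑en‑2‑yl)pent‑3‑en‑1‑yl]‑3,6‑dihydro‑2H‑pyran‑3‑yl 2‑methylpropanoate | CC(C)=CC(=O)C(C(C)=C)[C@H]1OCC=C(C)[C@@H]1OC(=O)C(C)C
F3 | step 6 | 2‑[3‑iodo‑4‑methyl‑2‑oxo‑1‑(prop‑1‑en‑2‑yl)pent‑3‑en‑1‑yl]‑4‑methyl‑3,6‑dihydro‑2H‑pyran‑3‑yl 2‑methylpropanoate | CC(C)=C(I)C(=O)C(C(C)=C)[C@H]1OCC=C(C)[C@@H]1OC(=O)C(C)C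
F4 | step 6 | 5‑methyl‑7‑oxo‑6‑(propan‑2‑ylidene)‑8‑(prop‑1‑en‑2‑yl)‑2‑oxabicyclo[3.3.1]non‑3‑en‑9‑yl 2‑methylpropanoate | O1[C@@H]2C(C(C)=C)C(=O)C(=C(C)C)[C@](C)(C=C1)[C@@H]2OC(=O)C(C)C
F5 | step 3 | 7‑methyl‑3‑(2‑methylprop‑2‑en‑1‑ylidene)‑4‑(prop‑1‑en‑2‑yl)‑2,9‑dioxabicyclo[3.3.1]non‑7‑en‑6‑one | C=C(C)C=C1O[C@H]2C=C(C)C(=O)[C@H](O2)C1C(C)=C
F6 | step 3 | 7‑methyl‑3‑(2‑methylprop‑2‑en‑1‑ylidene)‑4‑(prop‑1‑en‑2‑yl)‑2,9‑dioxabicyclo[3.3.1]non‑7‑en‑6‑ol (hydroxyl endo) | C=C(C)C=C1O[C@H]2C=C(C)[C@@H](O)[C@H](O2)C1C(C)=C
F7 | step 1 | 5‑methyl‑1‑(3‑methylfuran‑2‑yl)‑2‑(prop‑1‑en‑2‑yl)hex‑4‑ene‑1,3‑dione | CC(C)=CC(=O)C(C(C)=C)C(=O)c1occc1C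
F8 | step 7 | 4‑hydroxy‑5‑methyl‑3,7‑dioxo‑6,8‑di(prop‑1‑en‑2‑yl)‑2‑oxabicyclo[3.3.1]nonan‑9‑yl 2‑methylpropanoate | O1[C@@H]2C(C(C)=C)C(=O)C(C(C)=C)[C@](C)([C@@H](O)C1=O)[C@@H]2OC(=O)C(C)C
F9 | step 7 | methyl 2‑hydroxy‑2‑[3‑hydroxy‑1‑methyl‑2‑(2‑methylpropanoyloxy)‑5‑oxo‑4,6‑di(prop‑1‑en‑2‑yl)cyclohexyl]acetate (5β,7β) | O[C@@H]2[C@@H](C(C)=C)C(=O)[C@@H](C(C)=C)[C@](C)([C@@H](O)C(=O)OC)[C@@H]2OC(=O)C(C)C
F10 | step 7 | methyl 2‑[3,5‑dihydroxy‑1‑methyl‑2‑(2‑methylpropanoyloxy)‑4,6‑di(prop‑1‑en‑2‑yl)cyclohexyl]‑2‑hydroxyacetate | O[C@@H]2[C@@H](C(C)=C)[C@@H](O)[C@@H](C(C)=C)[C@](C)([C@@H](O)C(=O)OC)[C@@H]2OC(=O)C(C)C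
F11 | step 8 | tris(trimethylsilyl) ether of 13 | C[Si](C)(C)O[C@@H]2C(C(C)=C)C(=O)C(C(C)=C)[C@](C)([C@@H](O[Si](C)(C)C)CO[Si](C)(C)C)[C@@H]2OC(=O)C(C)C
F12 | step 8 | tris(trimethylsilyl) ether of 14 | C[Si](C)(C)O[C@@H]2[C@@H](C(C)=C)C(=O)[C@@H](C(C)=C)[C@](C)([C@@H](O[Si](C)(C)C)CO[Si](C)(C)C)[C@@H]2OC(=O)C(C)C
A1 | alternative 1 | all‑cis 5‑(tert‑butyldimethylsilyloxy)‑3‑methyl‑4,6‑di(prop‑1‑en‑2‑yl)cyclohex‑2‑en‑1‑one | O=C2[C@@H](C(C)=C)[C@@H](O[Si](C)(C)C(C)(C)C)[C@@H](C(C)=C)C(C)=C2
A2 | alternative 1 | 5‑(tert‑butyldimethylsilyloxy)‑3‑ethenyl‑3‑methyl‑4,6‑di(prop‑1‑en‑2‑yl)cyclohexan‑1‑one | O=C2[C@@H](C(C)=C)[C@@H](O[Si](C)(C)C(C)(C)C)[C@@H](C(C)=C)[C@](C)(C=C)C2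
A3 | alternative 2 | 6β‑hydroxy‑9α‑isobutyryloxy‑15‑oxogermacra‑1(10)E,4Z,11(13)‑trien‑8α,12‑olide | C=C1C(=O)O[C@@H]2[C@@H]1[C@@H](O)/C=C(C=O)/CC/C=C(C)/[C@@H]2OC(=O)C(C)C
A4 | alternative 2 | 1,2‑deoxy analogue of the target (C10 vinyl in place of the oxirane) | C=C1C(=O)O[C@@H]2[C@@H]1[C@@H](O)[C@@H](C(=C)C=O)[C@](C)(C=C)[C@@H]2OC(=O)C(C)C
A5 | alternative 3 | 3,5‑dimethoxy‑1‑methylcyclohexa‑2,5‑diene‑1‑carboxylic acid | COC1=CC(C)(C(=O)O)C=C(OC)C1
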